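Ring numbering: C1 (carbinol carrying C7), C2 (CHOH), C3 and C6 (CHOBz), C4=C5. Everything rests on disconnecting the C1–C7 bond. Because C7 and the C2 oxygen are cis on the cyclohexene ring, a CH2 nucleophile hung from O2 by a silicon atom is forced onto the correct face of a C1 carbonyl. Iodine–lithium exchange on an O2 (iodomethyl)dimethylsilyl ether thus forms C1–C7, the cis-fused O2–Si–C7–C1–C2 oxasilolane ring and the quaternary C1 stereocentre in one operation. The precursor is a conduritol A-derived cyclohex-4-en-1-one with 4-methoxybenzyl (PMB) ethers on O3 and O6, its carbonyl unveiled only after the tether is attached.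

Key step: step 13

Remark 1: the locants C1–C7 defined above are used for all cyclohexene intermediates, whatever the formal nomenclature numbering would be.
Remark 2 (assumption): the sense of induction of the copper–bis(oxazoline) benzoylation in step 8 is taken by analogy with simple cis-cycloalkane-1,2-diols; should the C2 hydroxyl be the one acylated, the mirror-image ligand is used and nothing else changes.
Remark 3: 2, 3 and 5 are racemic (one enantiomer drawn), 6 to 11 are meso, and from 13 on every compound is a single enantiomer.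

Step 1
Reactants: 1 cyclohexa-1,4-diene
Product: 2 rac-trans-4,5-dibromocyclohex-1-ene
Conditions: Br2 (1.0 equiv), CH2Cl2, −78 °C
Reagents that add atoms: bromine, BrBr
Why: Electrophilic anti addition of one equivalent of bromine through a bromonium ion to one of the two equivalent isolated alkenes gives the trans-dibromide and leaves the second alkene for dihydroxylation, over-bromination being held back by stoichiometry and low temperature.

Step 2
Reactants: 2 rac-trans-4,5-dibromocyclohex-1-ene
Product: 3 rac-(1R,2S,4R,5R)-4,5-dibromocyclohexane-1,2-diol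
Conditions: OsO4 (cat.), NMO, acetone/H2O, rt
Reagents that add atoms: N-methylmorpholine N-oxide, C[N+]1([O-])CCOCC1; water, O (both oxygens are handed on by the catalytic OsO4)
Why: Upjohn cis-dihydroxylation adds both hydroxyls suprafacially, and since the two alkene faces of the C2-symmetric dibromide are equivalent a single racemic cis-diol should result.

Step 3
Reactants: 3 rac-(1R,2S,4R,5R)-4,5-dibromocyclohexane-1,2-diol; 4 2,2-dimethoxypropane
Product: 5 rac-(3aR,5R,6R,7aS)-5,6-dibromo-2,2-dimethylhexahydro-1,3-benzodioxole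
Conditions: 2,2-dimethoxypropane, TsOH·H2O (cat.), acetone, rt
Reagents that add atoms: 2,2-dimethoxypropane (4), COC(C)(C)OC
Why: Acid-catalysed transketalisation closes the dioxolane on the cis-1,2-diol and does not touch the secondary bromides.

Step 4
Reactants: 5 rac-(3aR,5R,6R,7aS)-5,6-dibromo-2,2-dimethylhexahydro-1,3-benzodioxole
Product: 6 (3aR,7aS)-2,2-dimethyl-3a,7a-dihydro-1,3-benzodioxole (meso)
Conditions: DBU (3 equiv), toluene, 80 °C
Reagents that add atoms: none
Why: Twofold E2 dehydrobromination with the amidine base gives the conjugated cyclohexa-1,3-diene, erasing both bromine-bearing stereocentres and leaving the meso cis-diol acetonide, which is used at once because it dimerises slowly.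

Step 5
Reactants: 6 (3aR,7aS)-2,2-dimethyl-3a,7a-dihydro-1,3-benzodioxole
Product: 8 meso-(3aR,4S,7R,7aS)-2,2-dimethyl-3a,4,7,7a-tetrahydro-1,3-benzodioxole-4,7-diol, via endoperoxide 7 (not isolated)
Conditions: O2, tetraphenylporphyrin (cat.), visible light, CH2Cl2, 0 °C; then thiourea, MeOH, rt
Reagents that add atoms: dioxygen, O=O
Why: Singlet oxygen undergoes [4+2] cycloaddition to the diene on the face opposite the acetonide and thiourea reduces the O–O bond in the same pot, so the two new allylic C–O bonds are cis to each other and trans to the acetonide (conduritol A pattern).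

Step 6
Reactants: 8 meso-(3aR,4S,7R,7aS)-2,2-dimethyl-3a,4,7,7a-tetrahydro-1,3-benzodioxole-4,7-diol; 9 4-methoxybenzyl chloride
Product: 10 meso-(3aR,4S,7R,7aS)-4,7-bis[(4-methoxybenzyl)oxy]-2,2-dimethyl-3a,4,7,7a-tetrahydro-1,3-benzodioxole
Conditions: NaH (2.5 equiv), PMBCl (2.4 equiv), Bu4NI (cat.), DMF, 0 °C to rt
Reagents that add atoms: 4-methoxybenzyl chloride (9), COc1ccc(CCl)cc1
Why: Williamson etherification of both allylic alkoxides installs ethers that tolerate organolithium reagents, are poor leaving groups beta to the later ketone and can be removed oxidatively.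

Step 7
Reactants: 10 meso-(3aR,4S,7R,7aS)-4,7-bis[(4-methoxybenzyl)oxy]-2,2-dimethyl-3a,4,7,7a-tetrahydro-1,3-benzodioxole
Product: 11 meso-(1S,2R,3R,6S)-3,6-bis[(4-methoxybenzyl)oxy]cyclohex-4-ene-1,2-diol
Conditions: AcOH/H2O (4:1), 45 °C
Reagents that add atoms: none
Why: Mild aqueous acid hydrolyses the isopropylidene acetal while PMB ethers are stable to acetic acid, exposing the meso cis-1,2-diol.

Step 8
Reactants: 11 meso-(1S,2R,3R,6S)-3,6-bis[(4-methoxybenzyl)oxy]cyclohex-4-ene-1,2-diol; 12 benzoyl chloride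
Product: 13 (1S,2S,3R,6S)-2-hydroxy-3,6-bis[(4-methoxybenzyl)oxy]cyclohex-4-en-1-yl benzoate
Conditions: Cu(OTf)2 (5 mol %), (S,S)-Ph-BOX (5 mol %), BzCl (1.05 equiv), i-Pr2NEt, CH2Cl2, 0 °C
Reagents that add atoms: benzoyl chloride (12), O=C(Cl)c1ccccc1
Why: Copper–bis(oxazoline)-catalysed enantioselective monobenzoylation of a meso cis-1,2-diol, in which the diol chelates the chiral Cu(OTf)2–ligand complex and one enantiotopic hydroxyl (that on C1) is acylated, should fix the absolute configuration of all four existing stereocentres in one desymmetrisation.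

Step 9
Reactants: 13 (1S,2S,3R,6S)-2-hydroxy-3,6-bis[(4-methoxybenzyl)oxy]cyclohex-4-en-1-yl benzoate; 14 (bromomethyl)chlorodimethylsilane
Product: 15 (1R,2S,3R,6S)-2-{[(bromomethyl)dimethylsilyl]oxy}-3,6-bis[(4-methoxybenzyl)oxy]cyclohex-4-en-1-yl benzoate
Conditions: BrCH2SiMe2Cl (1.3 equiv), Et3N, DMAP (cat.), CH2Cl2, 0 °C
Reagents that add atoms: (bromomethyl)chlorodimethylsilane (14), C[Si](C)(Cl)CBr
Why: Silylation of the only free hydroxyl with the reactive chlorosilane under a mild amine base (too weak to move the benzoate) attaches the one-carbon tether to O2 while O1 is still masked, so that no free alpha-ketol is ever handled.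

Step 10
Reactants: 15 (1R,2S,3R,6S)-2-{[(bromomethyl)dimethylsilyl]oxy}-3,6-bis[(4-methoxybenzyl)oxy]cyclohex-4-en-1-yl benzoate
Product: 16 (1R,2S,3R,6S)-2-{[(iodomethyl)dimethylsilyl]oxy}-3,6-bis[(4-methoxybenzyl)oxy]cyclohex-4-en-1-yl benzoate
Conditions: NaI (5 equiv), acetone, rt, dark
Reagents that add atoms: sodium iodide, [Na+].[I-]
Why: Finkelstein exchange (SN2 at the CH2 next to silicon, driven by precipitation of NaBr) gives the iodide needed for fast halogen–lithium exchange and is done here, on a robust intermediate, so the ketone is not exposed to it.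

Step 11
Reactants: 16 (1R,2S,3R,6S)-2-{[(iodomethyl)dimethylsilyl]oxy}-3,6-bis[(4-methoxybenzyl)oxy]cyclohex-4-en-1-yl benzoate
Product: 17 (1R,2R,3R,6S)-2-{[(iodomethyl)dimethylsilyl]oxy}-3,6-bis[(4-methoxybenzyl)oxy]cyclohex-4-en-1-ol
Conditions: i-Bu2AlH (2.5 equiv), CH2Cl2, −78 °C; aq. potassium sodium tartrate
Reagents that add atoms: none
Why: Reductive cleavage of the benzoate by the aluminium hydride at low temperature frees the C1 hydroxyl without base or fluoride, so the labile silyl ether stays on O2 (no migration to the cis hydroxyl, which would amount to racemisation) and the iodide and PMB ethers persist.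

Step 12
Reactants: 17 (1R,2R,3R,6S)-2-{[(iodomethyl)dimethylsilyl]oxy}-3,6-bis[(4-methoxybenzyl)oxy]cyclohex-4-en-1-ol
Product: 18 (2S,3R,6S)-2-{[(iodomethyl)dimethylsilyl]oxy}-3,6-bis[(4-methoxybenzyl)oxy]cyclohex-4-en-1-one
Conditions: Dess–Martin periodinane (1.5 equiv), NaHCO3, CH2Cl2, 0 °C to rt
Reagents that add atoms: none
Why: Dess–Martin oxidation of the secondary alcohol under buffered, near-neutral conditions gives the alpha-silyloxy ketone without the base that would cause beta-elimination of an ether or epimerisation at C2 or C6, and the ketone is taken on directly.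

Step 13
Reactants: 18 (2S,3R,6S)-2-{[(iodomethyl)dimethylsilyl]oxy}-3,6-bis[(4-methoxybenzyl)oxy]cyclohex-4-en-1-one
Product: 21 cis-fused oxasilolane tertiary alcohol (1S,2S,3R,6S; ring O2–SiMe2–C7–C1–C2; PMB ethers on O3 and O6; free C1–OH), via silylmethyllithium 19 (not isolated), via lithium alkoxide 20 (not isolated)
Conditions: t-BuLi (2.1 equiv, slow addition), THF/Et2O/pentane (4:1:1), −100 °C; then AcOH in THF, −100 °C
Reagents that add atoms: none
Why: Iodine–lithium exchange at the CH2I group outruns attack of t-BuLi on the ketone at −100 °C (the second equivalent consumes the t-BuI formed), and the alpha-silyl carbanion, linked to C1 through Si, O2 and C2, adds at once to the carbonyl and forms the C1–C7 bond. The closest known reaction type is the halogen–lithium exchange-initiated intramolecular carbonyl addition (Parham-type cyclisation, an intramolecular Barbier reaction), here run on a silicon-tethered halomethylsilyl ether. The oxasilolane ring O2–Si–C7–C1–C2 closes in the 5-exo-trig mode. The new quaternary stereocentre C1 is controlled by the C2 stereocentre through the tether, because a five-membered ring fused to the cyclohexene can only be cis, so C7 enters on the O2 face and the C1 oxygen ends up cis to the C6 oxygen. The step needs chemoselectivity (exchange before carbonyl attack or enolisation) and facial selectivity, the first secured by the speed of exchange at iodine with slow addition of the base at −100 °C, the second by the short O–Si link. Protonation with AcOH at −100 °C keeps the lithium beta-silyl alkoxide from Peterson elimination.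

Step 14
Reactants: 21 cis-fused oxasilolane tertiary alcohol
Product: 22 oxasilolane triol (1S,2S,3R,6S; free hydroxyls on C1, C3 and C6)
Conditions: DDQ (2.4 equiv), CH2Cl2/pH 7 phosphate buffer (10:1), 0 °C
Reagents that add atoms: none
Why: Oxidative PMB cleavage by DDQ (hydride abstraction to the oxocarbenium ion and hydrolysis in the buffered two-phase medium) frees the C3 and C6 hydroxyls, while the silacycle and the tertiary alcohol offer nothing to oxidise.

Step 15
Reactants: 22 oxasilolane triol; 12 benzoyl chloride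
Product: 23 oxasilolane 3,6-dibenzoate (1S,2S,3R,6S; free tertiary C1–OH)
Conditions: BzCl (2.4 equiv), pyridine, DMAP (cat.), CH2Cl2, 0 °C
Reagents that add atoms: benzoyl chloride (12), O=C(Cl)c1ccccc1
Why: Acylation with benzoyl chloride and pyridine esterifies the two secondary allylic hydroxyls, whereas the hindered tertiary C1 hydroxyl does not react at 0 °C and O2 and C7 are still tied up in the silacycle.

Step 16
Reactants: 23 oxasilolane 3,6-dibenzoate
Product: 24 (1R,2S,3R,6S)-3,6-bis(benzoyloxy)-1-(hydroxymethyl)cyclohex-4-ene-1,2-diol (CNP0212417.5)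
Conditions: KF, KHCO3, 30% aq. H2O2, THF/MeOH (1:1), rt
Reagents that add atoms: hydrogen peroxide, OO
Why: Tamao–Fleming oxidation, in which fluoride and hydroperoxide give a hypervalent silicon peroxide and C7 migrates from silicon to oxygen, turns the Si–C7 bond into C7–OH and releases the C2 hydroxyl without touching any stereocentre.

Compound list
1 | cyclohexa-1,4-diene | C1=CCC=CC1 | starting material
2 | rac-trans-4,5-dibromocyclohex-1-ene (4R,5R enantiomer drawn) | Br[C@@H]1CC=CC[C@H]1Br | intermediate
3 | rac-(1R,2S,4R,5R)-4,5-dibromocyclohexane-1,2-diol (cis-diol, trans-dibromide) | O[C@H]1C[C@@H](Br)[C@H](Br)C[C@H]1O | intermediate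
4 | 2,2-dimethoxypropane | COC(C)(C)OC | starting material
5 | rac-(3aR,5R,6R,7aS)-5,6-dibromo-2,2-dimethylhexahydro-1,3-benzodioxole | CC1(C)O[C@H]2C[C@@H](Br)[C@H](Br)C[C@H]2O1 | intermediate
6 | (3aR,7aS)-2,2-dimethyl-3a,7a-dihydro-1,3-benzodioxole (meso; acetonide of cis-cyclohexa-3,5-diene-1,2-diol) | CC1(C)O[C@H]2C=CC=C[C@H]2O1 | intermediate
7 | endoperoxide, formed in the flask: acetonide of 2,3-dioxabicyclo[2.2.2]oct-5-ene-7,8-diol with the peroxide bridge on the face opposite the acetonide (meso) | CC1(C)O[C@H]2[C@H]3C=C[C@H](OO3)[C@H]2O1 | intermediate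
8 | meso-(3aR,4S,7R,7aS)-2,2-dimethyl-3a,4,7,7a-tetrahydro-1,3-benzodioxole-4,7-diol (2,3-O-isopropylidene-conduritol A; hydroxyls trans to the acetonide) | CC1(C)O[C@H]2[C@H](O)C=C[C@H](O)[C@H]2O1 | intermediate
9 | 4-methoxybenzyl chloride | COc1ccc(CCl)cc1 | starting material
10 | meso-(3aR,4S,7R,7aS)-4,7-bis[(4-methoxybenzyl)oxy]-2,2-dimethyl-3a,4,7,7a-tetrahydro-1,3-benzodioxole | CC1(C)O[C@H]2[C@H](OCc3ccc(OC)cc3)C=C[C@H](OCc3ccc(OC)cc3)[C@H]2O1 | intermediate
11 | meso-(1S,2R,3R,6S)-3,6-bis[(4-methoxybenzyl)oxy]cyclohex-4-ene-1,2-diol (1,4-di-O-PMB-conduritol A) | COc1ccc(cc1)CO[C@H]2C=C[C@@H](OCc3ccc(OC)cc3)[C@H](O)[C@@H]2O | intermediate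
12 | benzoyl chloride | O=C(Cl)c1ccccc1 | starting material
13 | (1S,2S,3R,6S)-2-hydroxy-3,6-bis[(4-methoxybenzyl)oxy]cyclohex-4-en-1-yl benzoate | COc1ccc(cc1)CO[C@H]2C=C[C@@H](OCc3ccc(OC)cc3)[C@H](O)[C@@H]2OC(=O)c4ccccc4 | intermediate
14 | (bromomethyl)chlorodimethylsilane | C[Si](C)(Cl)CBr | starting material
15 | (1R,2S,3R,6S)-2-{[(bromomethyl)dimethylsilyl]oxy}-3,6-bis[(4-methoxybenzyl)oxy]cyclohex-4-en-1-yl benzoate | COc1ccc(cc1)CO[C@H]2C=C[C@@H](OCc3ccc(OC)cc3)[C@H](O[Si](C)(C)CBr)[C@@H]2OC(=O)c4ccccc4 | intermediate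
16 | (1R,2S,3R,6S)-2-{[(iodomethyl)dimethylsilyl]oxy}-3,6-bis[(4-methoxybenzyl)oxy]cyclohex-4-en-1-yl benzoate | COc1ccc(cc1)CO[C@H]2C=C[C@@H](OCc3ccc(OC)cc3)[C@H](O[Si](C)(C)CI)[C@@H]2OC(=O)c4ccccc4 | intermediate
17 | (1R,2R,3R,6S)-2-{[(iodomethyl)dimethylsilyl]oxy}-3,6-bis[(4-methoxybenzyl)oxy]cyclohex-4-en-1-ol | COc1ccc(cc1)CO[C@H]2C=C[C@@H](OCc3ccc(OC)cc3)[C@H](O[Si](C)(C)CI)[C@@H]2O | intermediate
18 | (2S,3R,6S)-2-{[(iodomethyl)dimethylsilyl]oxy}-3,6-bis[(4-methoxybenzyl)oxy]cyclohex-4-en-1-one (key-step precursor) | COc1ccc(cc1)CO[C@H]2C=C[C@@H](OCc3ccc(OC)cc3)[C@H](O[Si](C)(C)CI)C2=O | intermediate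
19 | silylmethyllithium formed in the flask: 18 with Li in place of I | COc1ccc(cc1)CO[C@H]2C=C[C@@H](OCc3ccc(OC)cc3)[C@H](O[Si](C)(C)C[Li])C2=O | intermediate
20 | lithium alkoxide of 21, formed in the flask | COc1ccc(cc1)CO[C@H]2C=C[C@@H](OCc3ccc(OC)cc3)[C@H](O4)[C@]2(O[Li])C[Si]4(C)C | intermediate
21 | cis-fused oxasilolane tertiary alcohol, (1S,2S,3R,6S): 2,2-dimethyl-1-oxa-2-silacyclopentane ring O2–Si–C7–C1–C2 fused to the cyclohexene, PMB ethers on O3 and O6, free C1–OH cis to O6 (key-step product) | COc1ccc(cc1)CO[C@H]2C=C[C@@H](OCc3ccc(OC)cc3)[C@H](O4)[C@]2(O)C[Si]4(C)C | intermediate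
22 | oxasilolane triol, (1S,2S,3R,6S): as 21 with free hydroxyls on C3 and C6 | O[C@H]1C=C[C@@H](O)[C@H](O2)[C@]1(O)C[Si]2(C)C | intermediate
23 | oxasilolane 3,6-dibenzoate, (1S,2S,3R,6S): as 22 with benzoates on O3 and O6, tertiary C1–OH free | O=C(O[C@H]1C=C[C@@H](OC(=O)c2ccccc2)[C@H](O3)[C@]1(O)C[Si]3(C)C)c1ccccc1 | intermediate
24 | (1R,2S,3R,6S)-3,6-bis(benzoyloxy)-1-(hydroxymethyl)cyclohex-4-ene-1,2-diol (CNP0212417.5) | O=C(O[C@H]1C=C[C@@H](OC(=O)c2ccccc2)[C@H](O)[C@]1(O)CO)c1ccccc1 | target

Total step count: 16 steps.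
Longest linear sequence: 16 steps, from 1 to 24; compounds 4, 9, 12 and 14 are purchased.

Steps most likely to fail

1. Step 13. What may go wrong: the organolithium acts as a base, deprotonating next to the carbonyl at C2 or C6, after which an ether oxygen is lost and the ring aromatises; or t-BuLi attacks the carbonyl before the iodine is exchanged. The fallback gives up the tethered carbanion and forms the same C1–C7 bond by an intermolecular, chelation-controlled Grignard addition. It sets out from 18. Brief treatment with AcOH/THF/H2O at 0 °C hydrolyses the labile silyl ether to the hydroxy ketone (2S,3R,6S)-2-hydroxy-3,6-bis[(4-methoxybenzyl)oxy]cyclohex-4-en-1-one F1. F1 is added at −78 °C in THF to an excess of the silylmethyl Grignard reagent (i-PrO)Me2SiCH2MgCl (made from (chloromethyl)isopropoxydimethylsilane and Mg), after transmetalation with CeCl3 if its basicity has to be lowered. The first equivalent turns O2 into a magnesium alkoxide that chelates the C1 carbonyl, and the reagent should then attack from the face away from the C6 ether, which is the O2 face. This gives (1R,2S,3R,6S)-1-{[dimethyl(propan-2-yloxy)silyl]methyl}-3,6-bis[(4-methoxybenzyl)oxy]cyclohex-4-ene-1,2-diol F2. With a trace of pyridinium tosylate in CH2Cl2 the isopropoxysilane exchanges with the cis C2 hydroxyl, propan-2-ol is lost, and the route is rejoined at 21.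

2. Step 8. What may go wrong: poor discrimination between the two enantiotopic hydroxyls, because the flanking ether oxygens offer the copper centre competing chelation sites; or slow benzoate migration between O1 and O2 that erodes the enantiomeric purity. The fallback replaces catalytic desymmetrisation by a resolution through diastereomeric esters, which loses no material because the starting diol is meso. It sets out from 11. Esterification with one equivalent of (S)-2-methoxy-2-phenylacetic acid (DCC, DMAP cat., CH2Cl2, 0 °C) should give two monoesters: (1S,2S,3R,6S)-2-hydroxy-3,6-bis[(4-methoxybenzyl)oxy]cyclohex-4-en-1-yl (2S)-2-methoxy-2-phenylacetate F3, and the diastereomeric monoester with the acyl group on O2 and O1 free F4. They are separated by chromatography or crystallisation, and F4 is returned to 11 with K2CO3 in MeOH. F3 is taken through the conditions of steps 9 and 10 to the O2 (bromomethyl)dimethylsilyl ether of F3 F5 and then the O2 (iodomethyl)dimethylsilyl ether of F3 F6. i-Bu2AlH at −78 °C, as in step 11, then cleaves the auxiliary ester and the route is rejoined at 17.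

3. Step 16. What may go wrong: under the basic fluoride and peroxide conditions the C3 benzoate migrates to the C2 hydroxyl as it is set free, or a benzoate is cleaved by hydroperoxide. The fallback changes the order of events so that the silicon–carbon bond is oxidised before any ester is present. It sets out from 21. KF, KHCO3 and H2O2 in THF/MeOH give (1R,2S,3R,6S)-1-(hydroxymethyl)-3,6-bis[(4-methoxybenzyl)oxy]cyclohex-4-ene-1,2-diol F7. Et3SiCl and imidazole in DMF at 0 °C silylate the primary C7 and secondary C2 hydroxyls but not the tertiary one, giving the 2,7-bis(triethylsilyl) ether of F7 F8. DDQ in buffered CH2Cl2 removes both PMB groups to give the 3,6-diol F9. BzCl and pyridine give the 3,6-dibenzoate 2,7-bis(triethylsilyl) ether F10. HF·pyridine in THF/pyridine at 0 °C, an acidic medium in which benzoates do not migrate, removes both silyl groups and delivers 24.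

Further compounds
F1 | step 13 | (2S,3R,6S)-2-hydroxy-3,6-bis[(4-methoxybenzyl)oxy]cyclohex-4-en-1-one | COc1ccc(cc1)CO[C@H]2C=C[C@@H](OCc3ccc(OC)cc3)[C@H](O)C2=O
F2 | step 13 | (1R,2S,3R,6S)-1-{[dimethyl(propan-2-yloxy)silyl]methyl}-3,6-bis[(4-methoxybenzyl)oxy]cyclohex-4-ene-1,2-diol | COc1ccc(cc1)CO[C@H]2C=C[C@@H](OCc3ccc(OC)cc3)[C@H](O)[C@]2(O)C[Si](C)(C)OC(C)C
F3 | step 8 | (1S,2S,3R,6S)-2-hydroxy-3,6-bis[(4-methoxybenzyl)oxy]cyclohex-4-en-1-yl (2S)-2-methoxy-2-phenylacetate | COc1ccc(cc1)CO[C@H]2C=C[C@@H](OCc3ccc(OC)cc3)[C@H](O)[C@@H]2OC(=O)[C@@H](OC)c4ccccc4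
F4 | step 8 | diastereomeric monoester: (2S)-2-methoxy-2-phenylacetate on O2, O1 free | COc1ccc(cc1)CO[C@H]2C=C[C@@H](OCc3ccc(OC)cc3)[C@H](OC(=O)[C@@H](OC)c4ccccc4)[C@@H]2O
F5 | step 8 | O2 (bromomethyl)dimethylsilyl ether of F3 | COc1ccc(cc1)CO[C@H]2C=C[C@@H](OCc3ccc(OC)cc3)[C@H](O[Si](C)(C)CBr)[C@@H]2OC(=O)[C@@H](OC)c4ccccc4
F6 | step 8 | O2 (iodomethyl)dimethylsilyl ether of F3 | COc1ccc(cc1)CO[C@H]2C=C[C@@H](OCc3ccc(OC)cc3)[C@H](O[Si](C)(C)CI)[C@@H]2OC(=O)[C@@H](OC)c4ccccc4
F7 | step 16 | (1R,2S,3R,6S)-1-(hydroxymethyl)-3,6-bis[(4-methoxybenzyl)oxy]cyclohex-4-ene-1,2-diol | COc1ccc(cc1)CO[C@H]2C=C[C@@H](OCc3ccc(OC)cc3)[C@H](O)[C@]2(O)CO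
F8 | step 16 | 2,7-bis(triethylsilyl) ether of F7 (1S,2S,3R,6S) | COc1ccc(cc1)CO[C@H]2C=C[C@@H](OCc3ccc(OC)cc3)[C@H](O[Si](CC)(CC)CC)[C@]2(O)CO[Si](CC)(CC)CC
F9 | step 16 | 3,6-diol from F8 (1S,2S,3R,6S) | O[C@H]1C=C[C@@H](O)[C@H](O[Si](CC)(CC)CC)[C@]1(O)CO[Si](CC)(CC)CC
F10 | step 16 | 3,6-dibenzoate of F9 (1S,2S,3R,6S) | O=C(O[C@H]1C=C[C@@H](OC(=O)c2ccccc2)[C@H](O[Si](CC)(CC)CC)[C@]1(O)CO[Si](CC)(CC)CC)c1ccccc1
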